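**Plan**
- Retrosynthesis: the lactone of ring B (C4–C4a, O1–C2) is cut by a Pechmann-type disconnection to a 2,6-dioxygenated phenyl group. The lactone of ring C (C3–C4, O1–C2) is cut by a Perkin disconnection to an O7-acetic acid on ring A, and the lactone of ring A (C3–C4, O1–C2) by a Wittig disconnection to a salicylaldehyde.
- Enabling feature: the benzene ring of ring A carries C4 on C4a, oxygen on C8a and on C7, and the aryl group on C6. It is therefore a 5-aryl-2,4-dihydroxybenzoate, the dehydrogenated form of a 5-aryl-2,4-dioxocyclohexanecarboxylate, and its C4a–C5 and C7–C8 bonds are cut to ethyl acetoacetate and an ethyl 2-arylacrylate.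
- Forward order: the biaryl bond is present from the start as an aryl–C(sp2) bond made by acylating 2,6-dimethoxyphenyllithium. The carbocycle of ring A is annulated and dehydrogenated, then lactone A, lactone C and, after demethylation, lactone B are closed.
- The future O7 is distinguished from the future O1 by the hydrogen bond to the ester. It is alkylated once with a two-carbon arm at the alcohol level, which passes the hydride step and is later oxidised to the acid needed for ring C.
- Stereochemistry: the target has no stereocentre; the two labile sp3 centres of the dione disappear on aromatisation.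

Key step: step 3

Assumption: the biaryl axis between rings A and B is drawn without configuration and is treated as stereochemically undefined, so no atroposelective control is planned.

Step 1
Reactants: 1 1,3-dimethoxybenzene; 2 diethyl oxalate
Product: 4 ethyl 2-(2,6-dimethoxyphenyl)-2-oxoacetate, via 2,6-dimethoxyphenyllithium 3 (not isolated)
Conditions: n-BuLi, THF, 0 °C to rt; then inverse addition to 2 (excess), THF, −78 °C; aq. HCl
Reagents that add atoms: none
Why: Directed ortho-metalation places lithium at C2 between the two methoxy groups, and inverse addition of the hindered aryllithium to excess diethyl oxalate at low temperature should stop at mono-acylation because the tetrahedral alkoxide persists until the quench.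

Step 2
Reactants: 4 ethyl 2-(2,6-dimethoxyphenyl)-2-oxoacetate
Product: 5 ethyl 2-(2,6-dimethoxyphenyl)prop-2-enoate
Conditions: Ph3PCH3Br, KOtBu, THF, 0 °C to rt
Reagents that add atoms: methyltriphenylphosphonium bromide, C[P+](c1ccccc1)(c1ccccc1)c1ccccc1.[Br-]
Why: Wittig methylenation should take place only at the ketone carbonyl of the aryl glyoxylate, which is far more electrophilic than the neighbouring ester, and it delivers the 2-arylacrylate without the acid that a dehydration route would need and that could polymerise this electron-rich styrene.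

Step 3
Reactants: 5 ethyl 2-(2,6-dimethoxyphenyl)prop-2-enoate; 6 ethyl acetoacetate
Product: 8 ethyl 5-(2,6-dimethoxyphenyl)-2,4-dioxocyclohexane-1-carboxylate, via Michael adduct diethyl 2-acetyl-4-(2,6-dimethoxyphenyl)pentanedioate 7 (not isolated)
Conditions: NaOEt (1.1 equiv), 6 (1.2 equiv), EtOH, reflux; then aq. HCl, 0 °C
Reagents that add atoms: none
Why: Sodium ethoxide generates the doubly stabilised enolate of 6, which adds in a Michael reaction to the unsubstituted methylene terminus of acrylate 5 to give 7; after proton transfer the methyl-ketone enolate attacks the ester carbonyl beside the aryl-bearing carbon and expels ethoxide (Claisen condensation), and deprotonation of the resulting 1,3-dione draws the equilibria to the product. The closest known reaction type is the Michael–Claisen annulation of acetoacetates with α,β-unsaturated esters that gives dihydroresorcylates such as dihydroorsellinate. The six-membered carbocycle of ring A closes by 6-exo-trig attack on the ester carbonyl, forming the bonds that become C4a–C5 (Michael) and C7–C8 (Claisen) of the target. The two new sp3 centres (C1 and C5 of the dione) arise without control as an epimer and tautomer mixture, which is harmless because both become sp2 in step 4. The step needs Michael attack by the central carbon of 6 at the CH2 terminus and Claisen attack by the methyl carbon only: the first is secured by the acidity of the 1,3-dicarbonyl carbon and the open methylene of 5, the second because every other enolate–carbonyl pairing in 7 would give a four-membered ring, and the slight excess of 6 should suppress a second Michael addition.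

Step 4
Reactants: 8 ethyl 5-(2,6-dimethoxyphenyl)-2,4-dioxocyclohexane-1-carboxylate
Product: 9 ethyl 5-(2,6-dimethoxyphenyl)-2,4-dihydroxybenzoate
Conditions: 10% Pd/C, p-cymene, reflux, N2 sweep
Reagents that add atoms: none
Why: Catalytic dehydrogenation of a dihydroresorcylate over palladium removes one H2 across C5–C6 and the cyclohexenedione then tautomerises irreversibly to the resorcylate, and this reagent-free thermal method is chosen because halogen- or mercury-based aromatisations would attack the 1,3-dimethoxyarene.

Step 5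
Reactants: 9 ethyl 5-(2,6-dimethoxyphenyl)-2,4-dihydroxybenzoate
Product: 10 ethyl 5-(2,6-dimethoxyphenyl)-2-hydroxy-4-(2-hydroxyethoxy)benzoate
Conditions: BrCH2CH2OH (1.2 equiv), K2CO3, DMF, 70 °C
Reagents that add atoms: 2-bromoethanol, OCCBr
Why: In this Williamson etherification the hydroxyl ortho to the ester is held in a hydrogen bond to the carbonyl and is the weaker nucleophile, so carbonate base and a primary bromide should alkylate only the para hydroxyl (the future O7), installing the two-carbon arm of ring C at an oxidation level that is inert to hydride.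

Step 6
Reactants: 10 ethyl 5-(2,6-dimethoxyphenyl)-2-hydroxy-4-(2-hydroxyethoxy)benzoate
Product: 11 4-(2,6-dimethoxyphenyl)-5-(2-hydroxyethoxy)-2-(hydroxymethyl)phenol
Conditions: LiAlH4, THF, 0 °C to rt; then aq. potassium sodium tartrate
Reagents that add atoms: none
Why: Hydride reduction of a salicylate ester with LiAlH4 proceeds through the aluminium phenoxide to the benzylic alcohol, and because the para oxygen is already alkylated the product is an ordinary 2-hydroxybenzyl alcohol and not a self-condensing 2,4-dihydroxybenzyl alcohol, while the low temperature should prevent hydrogenolysis through a quinone methide.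

Step 7
Reactants: 11 4-(2,6-dimethoxyphenyl)-5-(2-hydroxyethoxy)-2-(hydroxymethyl)phenol
Product: 12 5-(2,6-dimethoxyphenyl)-2-hydroxy-4-(2-hydroxyethoxy)benzaldehyde
Conditions: MnO2 (activated, excess), CH2Cl2, rt
Reagents that add atoms: none
Why: Activated manganese dioxide oxidises benzylic alcohols but leaves saturated primary alcohols untouched, so this chemoselective oxidation should convert only the hydroxymethyl group into the salicylaldehyde.

Step 8
Reactants: 12 5-(2,6-dimethoxyphenyl)-2-hydroxy-4-(2-hydroxyethoxy)benzaldehyde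
Product: 14 6-(2,6-dimethoxyphenyl)-7-(2-hydroxyethoxy)-2H-chromen-2-one, via (E)-cinnamate ester 13 (not isolated)
Conditions: Ph3P=CHCO2Et, PhNEt2, reflux
Reagents that add atoms: ethyl (triphenylphosphoranylidene)acetate, CCOC(=O)C=P(c1ccccc1)(c1ccccc1)c1ccccc1
Why: Wittig olefination with the stabilised ylide gives the (E)-cinnamate, which at the boiling point of N,N-diethylaniline isomerises and closes onto the ortho phenol with loss of ethanol, the standard conversion of salicylaldehydes into 3,4-unsubstituted coumarins.

Step 9
Reactants: 14 6-(2,6-dimethoxyphenyl)-7-(2-hydroxyethoxy)-2H-chromen-2-one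
Product: 16 2-{[6-(2,6-dimethoxyphenyl)-2-oxo-2H-chromen-7-yl]oxy}acetic acid, via aryloxyacetaldehyde 15 (not isolated)
Conditions: TEMPO (cat.), PhI(OAc)2 (2.2 equiv), MeCN/H2O (1:1), rt
Reagents that add atoms: water, O
Why: Oxoammonium (TEMPO) oxidation with PhI(OAc)2 as terminal oxidant in aqueous acetonitrile takes a primary alcohol through the aldehyde hydrate to the carboxylic acid under conditions mild enough to spare the lactone and the dimethoxyarene.

Step 10
Reactants: 16 2-{[6-(2,6-dimethoxyphenyl)-2-oxo-2H-chromen-7-yl]oxy}acetic acid; 17 2-hydroxy-4-methoxybenzaldehyde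
Product: 20 6-(2,6-dimethoxyphenyl)-7-[(7-methoxy-2-oxo-2H-chromen-3-yl)oxy]-2H-chromen-2-one, via mixed acetic anhydride 18 (not isolated), via O-acylated salicylaldehyde ester 19 (not isolated)
Conditions: Ac2O, NaOAc, 140 °C
Reagents that add atoms: none
Why: In this Perkin-type condensation the mixed anhydride acylates the phenol of 17, the aryloxy-activated methylene then adds in an intramolecular aldol reaction to the neighbouring aldehyde and dehydration gives the 3-aryloxycoumarin, the classical construction of coumarin-3-yl coumarin-7-yl ethers from (coumarin-7-yloxy)acetic acids.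

Step 11
Reactants: 20 6-(2,6-dimethoxyphenyl)-7-[(7-methoxy-2-oxo-2H-chromen-3-yl)oxy]-2H-chromen-2-one
Product: 21 6-(2,6-dihydroxyphenyl)-7-[(7-hydroxy-2-oxo-2H-chromen-3-yl)oxy]-2H-chromen-2-one
Conditions: BBr3 (excess), CH2Cl2, −78 °C to rt; then H2O
Reagents that add atoms: none
Why: Lewis acid ether cleavage with BBr3 should remove all three aryl methyl groups by bromide attack on the O-methyl carbon of each borane adduct, while the two lactones and the aryl vinyl ether bridge, which offer no sp3 carbon for displacement, survive.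

Step 12
Reactants: 21 6-(2,6-dihydroxyphenyl)-7-[(7-hydroxy-2-oxo-2H-chromen-3-yl)oxy]-2H-chromen-2-one
Product: 23 7-hydroxy-8-{7-[(7-hydroxy-2-oxo-2H-chromen-3-yl)oxy]-2-oxo-2H-chromen-6-yl}-2H-chromen-2-one (target), via (Z)-cinnamate ester 22 (not isolated)
Conditions: HC≡CCO2Et, ZnCl2, dioxane, 100 °C
Reagents that add atoms: ethyl propiolate, CCOC(=O)C#C
Why: In this Pechmann-type coumarin synthesis in its propiolate form the Lewis acid-activated alkyne alkenylates the resorcinol ring ortho to one hydroxyl and para to the other (the two open positions are equivalent by symmetry and the carbon between the hydroxyls is blocked by ring A) and the (Z)-cinnamate lactonises to ring B, while the 7-hydroxycoumarin of ring C, deactivated by its lactone, should not compete, just as umbelliferone does not react further under the conditions that form it.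

**Compound list**
1 | 1,3-dimethoxybenzene | COc1cccc(OC)c1 | starting material
2 | diethyl oxalate | CCOC(=O)C(=O)OCC | starting material
3 | 2,6-dimethoxyphenyllithium (formed in the flask) | [Li]c1c(OC)cccc1OC | intermediate
4 | ethyl 2-(2,6-dimethoxyphenyl)-2-oxoacetate | CCOC(=O)C(=O)c1c(OC)cccc1OC | intermediate
5 | ethyl 2-(2,6-dimethoxyphenyl)prop-2-enoate | CCOC(=O)C(=C)c1c(OC)cccc1OC | intermediate
6 | ethyl acetoacetate | CCOC(=O)CC(C)=O | starting material
7 | diethyl 2-acetyl-4-(2,6-dimethoxyphenyl)pentanedioate (Michael adduct, diastereomer mixture, formed in the flask) | CCOC(=O)C(C(C)=O)CC(C(=O)OCC)c1c(OC)cccc1OC | intermediate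
8 | ethyl 5-(2,6-dimethoxyphenyl)-2,4-dioxocyclohexane-1-carboxylate (racemic, epimer and keto/enol tautomer mixture) | CCOC(=O)C1CC(c2c(OC)cccc2OC)C(=O)CC1=O | intermediate
9 | ethyl 5-(2,6-dimethoxyphenyl)-2,4-dihydroxybenzoate | CCOC(=O)c1cc(-c2c(OC)cccc2OC)c(O)cc1O | intermediate
10 | ethyl 5-(2,6-dimethoxyphenyl)-2-hydroxy-4-(2-hydroxyethoxy)benzoate | CCOC(=O)c1cc(-c2c(OC)cccc2OC)c(OCCO)cc1O | intermediate
11 | 4-(2,6-dimethoxyphenyl)-5-(2-hydroxyethoxy)-2-(hydroxymethyl)phenol | OCc1cc(-c2c(OC)cccc2OC)c(OCCO)cc1O | intermediate
12 | 5-(2,6-dimethoxyphenyl)-2-hydroxy-4-(2-hydroxyethoxy)benzaldehyde | O=Cc1cc(-c2c(OC)cccc2OC)c(OCCO)cc1O | intermediate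
13 | ethyl (E)-3-[5-(2,6-dimethoxyphenyl)-2-hydroxy-4-(2-hydroxyethoxy)phenyl]prop-2-enoate (formed in the flask) | CCOC(=O)/C=C/c1cc(-c2c(OC)cccc2OC)c(OCCO)cc1O | intermediate
14 | 6-(2,6-dimethoxyphenyl)-7-(2-hydroxyethoxy)-2H-chromen-2-one | O=c1ccc2cc(-c3c(OC)cccc3OC)c(OCCO)cc2o1 | intermediate
15 | 2-{[6-(2,6-dimethoxyphenyl)-2-oxo-2H-chromen-7-yl]oxy}acetaldehyde (formed in the flask) | O=CCOc1cc2oc(=O)ccc2cc1-c1c(OC)cccc1OC | intermediate
16 | 2-{[6-(2,6-dimethoxyphenyl)-2-oxo-2H-chromen-7-yl]oxy}acetic acid | OC(=O)COc1cc2oc(=O)ccc2cc1-c1c(OC)cccc1OC | intermediate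
17 | 2-hydroxy-4-methoxybenzaldehyde | COc1ccc(C=O)c(O)c1 | starting material
18 | acetic 2-{[6-(2,6-dimethoxyphenyl)-2-oxo-2H-chromen-7-yl]oxy}acetic anhydride (formed in the flask) | CC(=O)OC(=O)COc1cc2oc(=O)ccc2cc1-c1c(OC)cccc1OC | intermediate
19 | 2-formyl-5-methoxyphenyl 2-{[6-(2,6-dimethoxyphenyl)-2-oxo-2H-chromen-7-yl]oxy}acetate (formed in the flask) | COc1ccc(C=O)c(OC(=O)COc2cc3oc(=O)ccc3cc2-c2c(OC)cccc2OC)c1 | intermediate
20 | 6-(2,6-dimethoxyphenyl)-7-[(7-methoxy-2-oxo-2H-chromen-3-yl)oxy]-2H-chromen-2-one | O=c1ccc2cc(-c3c(OC)cccc3OC)c(Oc3cc4ccc(OC)cc4oc3=O)cc2o1 | intermediate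
21 | 6-(2,6-dihydroxyphenyl)-7-[(7-hydroxy-2-oxo-2H-chromen-3-yl)oxy]-2H-chromen-2-one | O=c1ccc2cc(-c3c(O)cccc3O)c(Oc3cc4ccc(O)cc4oc3=O)cc2o1 | intermediate
22 | ethyl (Z)-3-{2,4-dihydroxy-3-[7-[(7-hydroxy-2-oxo-2H-chromen-3-yl)oxy]-2-oxo-2H-chromen-6-yl]phenyl}prop-2-enoate (formed in the flask) | CCOC(=O)/C=C\c1ccc(O)c(-c2cc3ccc(=O)oc3cc2Oc2cc3ccc(O)cc3oc2=O)c1O | intermediate
23 | 7-hydroxy-8-{7-[(7-hydroxy-2-oxo-2H-chromen-3-yl)oxy]-2-oxo-2H-chromen-6-yl}-2H-chromen-2-one (CNP0215289.0) | O=c1ccc2cc(-c3c(O)ccc4ccc(=O)oc34)c(Oc3cc4ccc(O)cc4oc3=O)cc2o1 | target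

**Count**
Total steps: 12. Longest linear sequence: 12 steps (1 to 23); 2, 6 and 17 enter as single commercial building blocks.

**Steps most likely to fail**

Step 3. The ring closure may lose to side processes. Ethoxide can cleave the acetyl group of 7 (retro-Claisen), or a second acrylate can add, before the methyl-ketone enolate reaches the ester that sits beside the di-ortho-substituted aryl group. The fallback sets out from 1 and returns at 8, and it transposes the annulation so that the Claisen acceptor is an unhindered malonate ester. Aryllithium 3, made from 1 as in step 1, would be added to excess butane-2,3-dione (THF, −78 °C) to give 3-(2,6-dimethoxyphenyl)-3-hydroxybutan-2-one F1. Acid-catalysed dehydration (cat. TsOH, toluene, azeotropic removal of water) through the aryl-stabilised benzylic cation should give 3-(2,6-dimethoxyphenyl)but-3-en-2-one F2. Diethyl malonate and NaOEt in refluxing EtOH should then add to the methylene terminus to give diethyl 2-[2-(2,6-dimethoxyphenyl)-3-oxobutyl]propanedioate F3, whose methyl-ketone enolate closes onto a malonate ester, as in the dimedone synthesis. This gives the same dione 8, with the same Michael bond and the same carbocycle.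

Step 4. Dehydrogenation on the catalyst surface may be slower than thermal de-ethoxycarbonylation or retro-Claisen opening of the β-keto ester at the temperature required. The fallback sets out from 8 and returns at 9, and it replaces the thermal catalytic process by hydride abstraction from a preformed diene at room temperature. Silylation (TMSCl, Et3N, DMF) should give ethyl 5-(2,6-dimethoxyphenyl)-2,4-bis(trimethylsilyloxy)cyclohexa-1,3-diene-1-carboxylate F4. DDQ in CH2Cl2 at rt should remove hydride from C6, giving a cation stabilised by both silyloxy groups, and then the proton from C5, to give ethyl 5-(2,6-dimethoxyphenyl)-2,4-bis(trimethylsilyloxy)benzoate F5. Dilute aqueous HCl in THF then releases 9.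

Step 12. O-Vinylation of the three free phenols by the propiolate and slow C-alkenylation beside the crowded biaryl axis may give mixtures or incomplete conversion. The fallback sets out from 20 and returns at 23, and it builds ring B the way ring A was built. Rieche formylation (Cl2CHOMe, TiCl4, CH2Cl2, 0 °C) should strike the most electron-rich position of 20, ortho to one methoxy group and para to the other on the dimethoxyphenyl ring, giving 3-{7-[(7-methoxy-2-oxo-2H-chromen-3-yl)oxy]-2-oxo-2H-chromen-6-yl}-2,4-dimethoxybenzaldehyde F6. BBr3 in CH2Cl2 should then give 2,4-dihydroxy-3-{7-[(7-hydroxy-2-oxo-2H-chromen-3-yl)oxy]-2-oxo-2H-chromen-6-yl}benzaldehyde F7. Wittig olefination with Ph3P=CHCO2Et in refluxing PhNEt2 should pass through ethyl (E)-3-{2,4-dihydroxy-3-[7-[(7-hydroxy-2-oxo-2H-chromen-3-yl)oxy]-2-oxo-2H-chromen-6-yl]phenyl}prop-2-enoate F8, which isomerises and lactonises to 23.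

**Further compounds**
F1 | step 3 | 3-(2,6-dimethoxyphenyl)-3-hydroxybutan-2-one (racemic) | CC(=O)C(C)(O)c1c(OC)cccc1OC
F2 | step 3 | 3-(2,6-dimethoxyphenyl)but-3-en-2-one | CC(=O)C(=C)c1c(OC)cccc1OC
F3 | step 3 | diethyl 2-[2-(2,6-dimethoxyphenyl)-3-oxobutyl]propanedioate (racemic) | CCOC(=O)C(CC(C(C)=O)c1c(OC)cccc1OC)C(=O)OCC
F4 | step 4 | ethyl 5-(2,6-dimethoxyphenyl)-2,4-bis(trimethylsilyloxy)cyclohexa-1,3-diene-1-carboxylate (racemic) | CCOC(=O)C1=C(O[Si](C)(C)C)C=C(O[Si](C)(C)C)C(c2c(OC)cccc2OC)C1
F5 | step 4 | ethyl 5-(2,6-dimethoxyphenyl)-2,4-bis(trimethylsilyloxy)benzoate | CCOC(=O)c1cc(-c2c(OC)cccc2OC)c(O[Si](C)(C)C)cc1O[Si](C)(C)C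
F6 | step 12 | 3-{7-[(7-methoxy-2-oxo-2H-chromen-3-yl)oxy]-2-oxo-2H-chromen-6-yl}-2,4-dimethoxybenzaldehyde | O=Cc1ccc(OC)c(-c2cc3ccc(=O)oc3cc2Oc2cc3ccc(OC)cc3oc2=O)c1OC
F7 | step 12 | 2,4-dihydroxy-3-{7-[(7-hydroxy-2-oxo-2H-chromen-3-yl)oxy]-2-oxo-2H-chromen-6-yl}benzaldehyde | O=Cc1ccc(O)c(-c2cc3ccc(=O)oc3cc2Oc2cc3ccc(O)cc3oc2=O)c1O
F8 | step 12 | ethyl (E)-3-{2,4-dihydroxy-3-[7-[(7-hydroxy-2-oxo-2H-chromen-3-yl)oxy]-2-oxo-2H-chromen-6-yl]phenyl}prop-2-enoate | CCOC(=O)/C=C/c1ccc(O)c(-c2cc3ccc(=O)oc3cc2Oc2cc3ccc(O)cc3oc2=O)c1O
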